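**Retrosynthetic overview**
- The C30 target is cut at the ring A carbon–CH2 bond of the methylene-bearing unit: a right-unit alkyllithium adds to a left-unit α-methylene ketone, and the resulting tertiary allylic carbonate is reduced with palladium/formate to give the C–H / exocyclic C=CH2 array.
- Both bicyclic units come from one trans-fused keto-oxepane 11. The right unit is made by α-methylation, methylenation, face-selective epoxidation (sets the tertiary carbinol) and epoxide opening with PhSCH2Li; the left unit by α-methylenation.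
- 11 comes from bicyclic dienone 7 by ring B ketone reduction/silylation, hydrogenation, and a radical (HAT) hydrogenation that sets the trans ring fusion.
- Key step: catalytic enantioselective dearomative 7-endo conjugate addition of phenol-ynone 6, which forms ring B and the quaternary methyl stereocentre in one step from a flat aryl ether of 2-methylresorcinol.
- Ring order: ring A is the former benzene ring, ring B closes in the key step (once, used for both units), and the two bicycles are joined last.

Assumption: the C-3 carbinol made in step 5 is taken as R from the usual CBS model; it only masks the ring B ketone and is oxidised away in step 17.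
Numbering: 1-benzoxepine numbering (O1, C2 gem-dimethyl, C3, C4, C5, C5a quaternary C–CH3, C6–C9, C9a O-bearing CH); ring A = carbocycle, ring B = oxepane.

Step 1
Reactants: 1 2-methylbenzene-1,3-diol (2-methylresorcinol); 2 ethyl 2-bromo-2-methylpropanoate
Product: 3 ethyl 2-(3-hydroxy-2-methylphenoxy)-2-methylpropanoate
Conditions: K2CO3, DMF, 70 °C (3 equiv of 1, excess recovered)
Reagents that add atoms: none
Why: Williamson-type O-alkylation of the phenoxide with the tertiary α-bromo ester (the standard fibrate ether synthesis) works because the α-carbonyl group accelerates substitution at the tertiary carbon, and an excess of the symmetric diol keeps the reaction at the mono-ether, no stereocentre being formed.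

Step 2
Reactants: 3 ethyl 2-(3-hydroxy-2-methylphenoxy)-2-methylpropanoate
Product: 4 ethyl 2-(6-bromo-3-hydroxy-2-methylphenoxy)-2-methylpropanoate
Conditions: NBS, MeCN, −20 °C
Reagents that add atoms: N-bromosuccinimide (O=C1CCC(=O)N1Br)
Why: Electrophilic aromatic bromination goes to the only position para to the free phenol OH, which blocks that carbon so that in step 4 the tether can only attack the methyl-bearing ortho carbon, no stereocentre being formed.

Step 3
Reactants: 4 ethyl 2-(6-bromo-3-hydroxy-2-methylphenoxy)-2-methylpropanoate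
Product: 6 4-(6-bromo-3-hydroxy-2-methylphenoxy)-4-methylpent-1-yn-3-one, via Weinreb amide 5 (not isolated)
Conditions: MeNHOMe·HCl, i-PrMgCl, THF, −20 °C; then HC≡CMgBr, 0 °C; cold aq NaHSO4
Reagents that add atoms: ethynylmagnesium bromide (C#C[Mg]Br)
Why: One-pot Weinreb amide formation from the ester with Me(MeO)NMgCl followed by Grignard addition of the ethynyl reagent stops at the ketone because of the stable five-membered magnesium chelate, the phenol being carried as its magnesium phenoxide and no stereocentre being formed.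

Step 4
Reactants: 6 4-(6-bromo-3-hydroxy-2-methylphenoxy)-4-methylpent-1-yn-3-one
Product: 7 (5aR)-9-bromo-2,2,5a-trimethyl-2H-1-benzoxepine-3,6(5aH)-dione
Conditions: quinine- or quinidine-derived 3,5-bis(trifluoromethyl)phenyl squaramide (10 mol%, pseudoenantiomer chosen to give (5aR)-7), toluene (0.01 M), −20 °C to rt
Reagents that add atoms: none
Why: Proposed new method: the bifunctional squaramide deprotonates the phenol and holds the ammonium phenolate and the hydrogen-bonded ynone carbonyl in a chiral ion pair, so that the methyl-bearing ortho carbon (para position blocked by Br) adds to the alkyne terminus in a 7-endo-dig conjugate addition from one enantiotopic face and protonation of the allenolate gives the dienone that cannot rearomatise, with the quaternary C-5a stereocentre set as R and with the alkyne acceptor supplying enough driving force to make the dearomatisation irreversible, the closest known reaction type being the organocatalytic asymmetric dearomative Michael addition of 2-naphthols and phenols to ynones and nitroalkenes.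

Step 5
Reactants: 7 (5aR)-9-bromo-2,2,5a-trimethyl-2H-1-benzoxepine-3,6(5aH)-dione
Product: 8 (3R,5aR)-9-bromo-3-hydroxy-2,2,5a-trimethyl-3,5a-dihydro-2H-1-benzoxepin-6-one
Conditions: (S)-Me-CBS oxazaborolidine (20 mol%), catecholborane, toluene/CH2Cl2, −78 °C
Reagents that add atoms: none
Why: Corey–Bakshi–Shibata reduction attacks only the ring B enone carbonyl, which is activated by the α-oxygen while the ring A carbonyl is a deactivated doubly vinylogous ester, and the catalyst sets C-3 as R (large group = quaternary C-2) so that any minor 5a-enantiomer becomes a separable diastereomer.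

Step 6
Reactants: 8 (3R,5aR)-9-bromo-3-hydroxy-2,2,5a-trimethyl-3,5a-dihydro-2H-1-benzoxepin-6-one
Product: 9 (3R,5aR)-9-bromo-3-[(tert-butyldimethylsilyl)oxy]-2,2,5a-trimethyl-3,5a-dihydro-2H-1-benzoxepin-6-one
Conditions: TBSOTf, 2,6-lutidine, CH2Cl2, −78 to 0 °C
Reagents that add atoms: tert-butyldimethylsilyl triflate (CC(C)(C)[Si](C)(C)OS(=O)(=O)C(F)(F)F)
Why: Silylation of the hindered secondary allylic alcohol with a silyl triflate and a hindered pyridine base is standard and gives a group that survives the enolate, ylide, peracid and organolithium steps that follow, no stereocentre being changed.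

Step 7
Reactants: 9 (3R,5aR)-9-bromo-3-[(tert-butyldimethylsilyl)oxy]-2,2,5a-trimethyl-3,5a-dihydro-2H-1-benzoxepin-6-one
Product: 10 (3R,5aR)-3-[(tert-butyldimethylsilyl)oxy]-2,2,5a-trimethyl-3,4,5,5a,7,8-hexahydro-2H-1-benzoxepin-6-one (C9=C9a enol ether)
Conditions: H2 (1 atm), 5% Pd/C, Et3N, EtOAc, rt, stopped after 3 equiv H2
Reagents that add atoms: none
Why: Heterogeneous hydrogenation saturates the two disubstituted C=C bonds (the enone C7=C8 first, then the ring B cis-alkene) and hydrogenolyses the vinylic C–Br bond with the amine taking up HBr, while the trisubstituted enol ether next to the quaternary carbon is left for the stereocontrolled step 8, no stereocentre being formed.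

Step 8
Reactants: 10 (3R,5aR)-3-[(tert-butyldimethylsilyl)oxy]-2,2,5a-trimethyl-3,4,5,5a,7,8-hexahydro-2H-1-benzoxepin-6-one
Product: 11 (3R,5aR,9aS)-3-[(tert-butyldimethylsilyl)oxy]-2,2,5a-trimethyloctahydro-1-benzoxepin-6(2H)-one (trans-fused)
Conditions: Mn(dpm)3 (10 mol%), PhSiH3, t-BuOOH, degassed i-PrOH, rt
Reagents that add atoms: none
Why: Radical hydrogenation by metal-hydride hydrogen atom transfer (Shenvi-type HAT hydrogenation) adds a hydrogen atom to C-9 to give the tertiary α-alkoxy radical at C-9a, which takes its second hydrogen axially on the face opposite the axial 5a-methyl group and so gives the trans ring fusion (9aS), as in the HAT hydrogenation of angular-methyl octalins to trans-decalins where surface hydrogenation tends to give the cis isomer.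

Step 9
Reactants: 11 (3R,5aR,9aS)-3-[(tert-butyldimethylsilyl)oxy]-2,2,5a-trimethyloctahydro-1-benzoxepin-6(2H)-one
Product: 13 (3R,5aR,7S,9aS)-3-[(tert-butyldimethylsilyl)oxy]-2,2,5a,7-tetramethyloctahydro-1-benzoxepin-6(2H)-one, via lithium enolate 12 (not isolated)
Conditions: LDA, THF, −78 °C; MeI, −78 to −20 °C; NaOMe (cat.), MeOH on work-up
Reagents that add atoms: iodomethane (CI)
Why: Regiospecific enolate alkylation, C-7 being the only enolisable position, puts the methyl group equatorial and trans to the axial 5a-methyl group (7S) because the alternative would be syn-diaxial with it, and the brief base equilibration secures this thermodynamic epimer.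

Step 10
Reactants: 13 (3R,5aR,7S,9aS)-3-[(tert-butyldimethylsilyl)oxy]-2,2,5a,7-tetramethyloctahydro-1-benzoxepin-6(2H)-one
Product: 14 (3R,5aS,7S,9aS)-tert-butyldimethyl[(2,2,5a,7-tetramethyl-6-methylidenedecahydro-1-benzoxepin-3-yl)oxy]silane
Conditions: Ph3PCH3Br, KOt-Bu, toluene, 100 °C
Reagents that add atoms: methyltriphenylphosphonium bromide (C[P+](c1ccccc1)(c1ccccc1)c1ccccc1.[Br-])
Why: Wittig methylenation with excess ylide at high temperature (Fitjer conditions) is the established way to methylenate a ketone flanked by a quaternary and a tertiary carbon, and any epimerisation at C-7 returns to the more stable equatorial isomer.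

Step 11
Reactants: 14 (3R,5aS,7S,9aS)-tert-butyldimethyl[(2,2,5a,7-tetramethyl-6-methylidenedecahydro-1-benzoxepin-3-yl)oxy]silane
Product: 15 6-spiro-oxirane of 14 (oxirane O axial on the face opposite 5a-CH3; oxirane CH2 equatorial)
Conditions: mCPBA, NaHCO3, CH2Cl2, 0 °C
Reagents that add atoms: 3-chloroperbenzoic acid (OOC(=O)c1cccc(Cl)c1)
Why: Prilezhaev epoxidation delivers oxygen to the exocyclic alkene from the face opposite the axial 5a-methyl group on the neighbouring carbon, which sets the future tertiary carbinol with an axial C–O bond and an equatorial CH2 group, the configuration that direct addition of a carbon nucleophile to ketone 13 would not give.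

Step 12
Reactants: 15 6-spiro-oxirane of 14
Product: 17 triethylsilyl ether of the tertiary carbinol carrying the 2-(phenylsulfanyl)ethyl chain, via lithium alkoxide 16 (not isolated)
Conditions: PhSCH3, n-BuLi, DABCO, THF, 0 °C; add 15, 0 to 45 °C; then Et3SiCl, DMPU, 0 °C to rt
Reagents that add atoms: (phenylsulfanyl)methyllithium from thioanisole ([Li]CSc1ccccc1); chlorotriethylsilane (CC[Si](Cl)(CC)CC)
Why: SN2 opening of the 2,2-disubstituted epoxide at its CH2 carbon by (phenylsulfanyl)methyllithium (the Corey–Seebach reagent) adds the second bridge carbon without touching the carbinol stereocentre, and silylation of the tertiary lithium alkoxide in the same flask protects it for the coupling.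

Step 13
Reactants: 11 (3R,5aR,9aS)-3-[(tert-butyldimethylsilyl)oxy]-2,2,5a-trimethyloctahydro-1-benzoxepin-6(2H)-one
Product: 18 (3R,5aR,9aS)-3-[(tert-butyldimethylsilyl)oxy]-2,2,5a-trimethyl-7-methylideneoctahydro-1-benzoxepin-6(2H)-one
Conditions: (CH2O)n, i-Pr2NH·CF3CO2H, THF, 65 °C
Reagents that add atoms: formaldehyde as paraformaldehyde (C=O)
Why: Mannich-type α-methylenation (Gras conditions) condenses formaldehyde at C-7, the only enolisable position, through the aminomethyl ketone and eliminates the amine to give the exocyclic enone, no stereocentre being changed.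

Step 14
Reactants: 17 triethylsilyl ether of the tertiary carbinol carrying the 2-(phenylsulfanyl)ethyl chain; 18 (3R,5aR,9aS)-3-[(tert-butyldimethylsilyl)oxy]-2,2,5a-trimethyl-7-methylideneoctahydro-1-benzoxepin-6(2H)-one
Product: 21 tertiary allylic methyl carbonate of the coupled bis-bicycle, via alkyllithium 19 (not isolated), via lithium alkoxide 20 (not isolated)
Conditions: LiDBB (2.2 equiv, preformed in THF), THF, −78 °C; add 18, −78 °C; then ClCO2Me, −78 to 0 °C
Reagents that add atoms: methyl chloroformate (COC(=O)Cl)
Why: Reductive lithiation of the alkyl phenyl sulfide (Cohen–Screttas C–S cleavage) gives the primary alkyllithium, which undergoes 1,2-addition to the enone carbonyl from the axial direction opposite the 5a-methyl group, and the tertiary allylic alkoxide is acylated in the same flask, the configuration of this carbinol carbon being unimportant because it is reset in step 15.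

Step 15
Reactants: 21 tertiary allylic methyl carbonate of the coupled bis-bicycle
Product: 22 coupled bis-bicycle with 6-H axial and 7-methylidene in the left unit (two TBS ethers and one TES ether)
Conditions: Pd(OAc)2 (5 mol%), n-Bu3P (20 mol%), HCO2H, Et3N, THF, 40 °C
Reagents that add atoms: none
Why: Tsuji–Trost-type formate hydrogenolysis, in which zerovalent palladium ionises the tertiary allylic carbonate to a π-allyl complex on the less hindered face opposite the 5a-methyl group, decarboxylation of formate gives a palladium hydride, and reductive elimination places hydrogen on the more substituted allyl terminus C-6 from that face, keeps the exocyclic methylene and leaves the side chain equatorial and cis to the 5a-methyl group as in the target.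

Step 16
Reactants: 22 coupled bis-bicycle with 6-H axial and 7-methylidene in the left unit
Product: 23 triol (both ring B C-3 carbinols and the tertiary carbinol free)
Conditions: TBAF, THF, 50 °C
Reagents that add atoms: none
Why: Fluoride cleaves the Si–O bonds of the two secondary TBS ethers and the tertiary TES ether without affecting the exocyclic alkene or any stereocentre.

Step 17
Reactants: 23 triol
Product: 24 CNP0218659.1 (target)
Conditions: Dess–Martin periodinane, NaHCO3, CH2Cl2, rt
Reagents that add atoms: none
Why: Dess–Martin oxidation converts both hindered secondary ring B carbinols into the oxepan-3-ones under buffered neutral conditions, leaves the tertiary alcohol and the 1,1-disubstituted alkene alone, and removes the two auxiliary C-3 stereocentres.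

**Compound list**
1 | 2-methylbenzene-1,3-diol (2-methylresorcinol) | Cc1c(O)cccc1O | starting material
2 | ethyl 2-bromo-2-methylpropanoate | CCOC(=O)C(C)(C)Br | starting material
3 | ethyl 2-(3-hydroxy-2-methylphenoxy)-2-methylpropanoate | CCOC(=O)C(C)(C)Oc1cccc(O)c1C | intermediate
4 | ethyl 2-(6-bromo-3-hydroxy-2-methylphenoxy)-2-methylpropanoate | CCOC(=O)C(C)(C)Oc1c(Br)ccc(O)c1C | intermediate
5 | 2-(6-bromo-3-hydroxy-2-methylphenoxy)-N-methoxy-N,2-dimethylpropanamide (Weinreb amide, magnesium phenoxide in the flask) | CON(C)C(=O)C(C)(C)Oc1c(Br)ccc(O)c1C | intermediate (not isolated)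
6 | 4-(6-bromo-3-hydroxy-2-methylphenoxy)-4-methylpent-1-yn-3-one | C#CC(=O)C(C)(C)Oc1c(Br)ccc(O)c1C | intermediate
7 | (5aR)-9-bromo-2,2,5a-trimethyl-2H-1-benzoxepine-3,6(5aH)-dione | C1=CC(Br)=C2OC(C)(C)C(=O)C=C[C@@]2(C)C1=O | intermediate
8 | (3R,5aR)-9-bromo-3-hydroxy-2,2,5a-trimethyl-3,5a-dihydro-2H-1-benzoxepin-6-one | C1=CC(Br)=C2OC(C)(C)[C@H](O)C=C[C@@]2(C)C1=O | intermediate
9 | (3R,5aR)-9-bromo-3-[(tert-butyldimethylsilyl)oxy]-2,2,5a-trimethyl-3,5a-dihydro-2H-1-benzoxepin-6-one | C1=CC(Br)=C2OC(C)(C)[C@H](O[Si](C)(C)C(C)(C)C)C=C[C@@]2(C)C1=O | intermediate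
10 | (3R,5aR)-3-[(tert-butyldimethylsilyl)oxy]-2,2,5a-trimethyl-3,4,5,5a,7,8-hexahydro-2H-1-benzoxepin-6-one (C9=C9a enol ether) | C1CC=C2OC(C)(C)[C@H](O[Si](C)(C)C(C)(C)C)CC[C@@]2(C)C1=O | intermediate
11 | (3R,5aR,9aS)-3-[(tert-butyldimethylsilyl)oxy]-2,2,5a-trimethyloctahydro-1-benzoxepin-6(2H)-one (trans-fused, 9a-H anti to 5a-CH3) | C1CC[C@@H]2OC(C)(C)[C@H](O[Si](C)(C)C(C)(C)C)CC[C@@]2(C)C1=O | intermediate
12 | lithium enolate of 11 (C6–OLi, C6=C7) | C=1CC[C@@H]2OC(C)(C)[C@H](O[Si](C)(C)C(C)(C)C)CC[C@@]2(C)C=1O[Li] | intermediate (not isolated)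
13 | (3R,5aR,7S,9aS)-3-[(tert-butyldimethylsilyl)oxy]-2,2,5a,7-tetramethyloctahydro-1-benzoxepin-6(2H)-one (7-CH3 equatorial, trans to 5a-CH3) | O=C1[C@@H](C)CC[C@@H]2OC(C)(C)[C@H](O[Si](C)(C)C(C)(C)C)CC[C@]21C | intermediate
14 | (3R,5aS,7S,9aS)-tert-butyldimethyl[(2,2,5a,7-tetramethyl-6-methylidenedecahydro-1-benzoxepin-3-yl)oxy]silane | C=C1[C@@H](C)CC[C@@H]2OC(C)(C)[C@H](O[Si](C)(C)C(C)(C)C)CC[C@]21C | intermediate
15 | 6-spiro-oxirane of 14; oxirane O axial and anti to 5a-CH3, oxirane CH2 equatorial | O1C[C@@]12[C@@H](C)CC[C@@H]3OC(C)(C)[C@H](O[Si](C)(C)C(C)(C)C)CC[C@]32C | intermediate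
16 | lithium 6-alkoxide carrying the 6-[2-(phenylsulfanyl)ethyl] chain (O axial, chain equatorial; other centres as in 13) | c1ccccc1SCC[C@]1(O[Li])[C@@H](C)CC[C@@H]2OC(C)(C)[C@H](O[Si](C)(C)C(C)(C)C)CC[C@]21C | intermediate (not isolated)
17 | triethylsilyl ether of 16: 3-OTBS, 6-OTES, 6-[2-(phenylsulfanyl)ethyl]-2,2,5a,7-tetramethyldecahydro-1-benzoxepine | c1ccccc1SCC[C@]1(O[Si](CC)(CC)CC)[C@@H](C)CC[C@@H]2OC(C)(C)[C@H](O[Si](C)(C)C(C)(C)C)CC[C@]21C | intermediate
18 | (3R,5aR,9aS)-3-[(tert-butyldimethylsilyl)oxy]-2,2,5a-trimethyl-7-methylideneoctahydro-1-benzoxepin-6(2H)-one | C=C1CC[C@@H]2OC(C)(C)[C@H](O[Si](C)(C)C(C)(C)C)CC[C@@]2(C)C1=O | intermediate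
19 | primary alkyllithium from 17 (Li in place of SPh) | [Li]CC[C@]1(O[Si](CC)(CC)CC)[C@@H](C)CC[C@@H]2OC(C)(C)[C@H](O[Si](C)(C)C(C)(C)C)CC[C@]21C | intermediate (not isolated)
20 | lithium tertiary allylic alkoxide from 19 + 18 (new C–C bond at left C-6, chain axial and anti to 5a-CH3, O equatorial) | C=C1CC[C@@H]2OC(C)(C)[C@H](O[Si](C)(C)C(C)(C)C)CC[C@@]2(C)[C@@]1(O[Li])CC[C@]1(O[Si](CC)(CC)CC)[C@@H](C)CC[C@@H]2OC(C)(C)[C@H](O[Si](C)(C)C(C)(C)C)CC[C@]21C | intermediate (not isolated)
21 | methyl carbonate of 20 | C=C1CC[C@@H]2OC(C)(C)[C@H](O[Si](C)(C)C(C)(C)C)CC[C@@]2(C)[C@@]1(OC(=O)OC)CC[C@]1(O[Si](CC)(CC)CC)[C@@H](C)CC[C@@H]2OC(C)(C)[C@H](O[Si](C)(C)C(C)(C)C)CC[C@]21C | intermediate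
22 | coupled bis-bicycle, left unit 6-H axial (chain equatorial, cis to 5a-CH3) and 7-methylidene; 3-OTBS in both units, tertiary OTES in right unit | C=C1CC[C@@H]2OC(C)(C)[C@H](O[Si](C)(C)C(C)(C)C)CC[C@@]2(C)[C@@H]1CC[C@]1(O[Si](CC)(CC)CC)[C@@H](C)CC[C@@H]2OC(C)(C)[C@H](O[Si](C)(C)C(C)(C)C)CC[C@]21C | intermediate
23 | triol: 22 with all three silyl groups removed | C=C1CC[C@@H]2OC(C)(C)[C@H](O)CC[C@@]2(C)[C@@H]1CC[C@]1(O)[C@@H](C)CC[C@@H]2OC(C)(C)[C@H](O)CC[C@]21C | intermediate
24 | CNP0218659.1 | C=C1CC[C@@H]2OC(C)(C)C(=O)CC[C@@]2(C)[C@@H]1CC[C@]1(O)[C@@H](C)CC[C@@H]2OC(C)(C)C(=O)CC[C@]21C | target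

**Step count and risk**
Total steps: 17. Longest linear sequence: 16 (steps 1–12, then 14–17); step 13 is the one-step side branch from 11.

Most likely to fail, first: step 4 (the dearomative cyclisation, which may be slow, unselective or poorly enantioselective). The fallback sets out from 6 and comes back at 8. Ynone 6 is cyclised without a chiral catalyst (DBU, 10 mol%, toluene, high dilution) to the racemic dienone F1. The CBS reduction of step 5 is then run on the racemate. Because the catalyst fixes C-3 as R in both enantiomers, they become the diastereomers 8 and the (3R,5aS)-alcohol F2, which are separated by chromatography. This is a resolution (at most 50%) in place of asymmetric catalysis.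

Second: step 8 (the trans ring fusion). The fallback sets out from 10 and comes back at 11. It is an ionic hydrogenation (CF3CO2H, Et3SiH, CH2Cl2, −40 °C): the enol ether is protonated at C-9 to the bicyclic oxocarbenium ion, and the silane delivers hydride axially, anti to the 5a-methyl group. This is a cationic instead of a radical hydrogen delivery, and I am not certain it favours trans either; it makes no new compound (F0), and the cis isomer, if formed, is separated at 11.

Third: step 15 (regio- and face-selectivity of the palladium hydrogenolysis on a hindered tertiary allylic carbonate). The fallback sets out from 20 and comes back at 22. The alkoxide 20 is quenched with aqueous NH4Cl to the tertiary allylic alcohol F3. A rhenium-catalysed 1,3-transposition (Ph3SiOReO3, Et2O, 0 °C) gives the primary allylic alcohol with the tetrasubstituted ring alkene F4. Myers reductive transposition (2-nitrobenzenesulfonylhydrazide, PPh3, DEAD, THF, −30 °C to rt) passes through the N-allylic sulfonylhydrazine F5 and the monoalkyl diazene F6. The diazene loses dinitrogen in a retro-ene step that puts hydrogen on C-6 from the less hindered face and moves the double bond to the exocyclic position, giving 22 without a metal π-allyl.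

Further compounds
F1 | step 4 | racemic 9-bromo-2,2,5a-trimethyl-2H-1-benzoxepine-3,6(5aH)-dione | C1=CC(Br)=C2OC(C)(C)C(=O)C=CC2(C)C1=O
F2 | step 4 | (3R,5aS)-9-bromo-3-hydroxy-2,2,5a-trimethyl-3,5a-dihydro-2H-1-benzoxepin-6-one | C1=CC(Br)=C2OC(C)(C)[C@H](O)C=C[C@]2(C)C1=O
F0 | step 8 | none | none
F3 | step 15 | tertiary allylic alcohol (protonated 20) | C=C1CC[C@@H]2OC(C)(C)[C@H](O[Si](C)(C)C(C)(C)C)CC[C@@]2(C)[C@@]1(O)CC[C@]1(O[Si](CC)(CC)CC)[C@@H](C)CC[C@@H]2OC(C)(C)[C@H](O[Si](C)(C)C(C)(C)C)CC[C@]21C
F4 | step 15 | transposed primary allylic alcohol (left unit 7-hydroxymethyl, C6=C7 tetrasubstituted alkene) | OCC=1CC[C@@H]2OC(C)(C)[C@H](O[Si](C)(C)C(C)(C)C)CC[C@@]2(C)C=1CC[C@]1(O[Si](CC)(CC)CC)[C@@H](C)CC[C@@H]2OC(C)(C)[C@H](O[Si](C)(C)C(C)(C)C)CC[C@]21C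
F5 | step 15 | N-allylic N-(2-nitrobenzenesulfonyl)hydrazine from F4 | NN(CC=1CC[C@@H]2OC(C)(C)[C@H](O[Si](C)(C)C(C)(C)C)CC[C@@]2(C)C=1CC[C@]1(O[Si](CC)(CC)CC)[C@@H](C)CC[C@@H]2OC(C)(C)[C@H](O[Si](C)(C)C(C)(C)C)CC[C@]21C)S(=O)(=O)c1ccccc1[N+](=O)[O-]
F6 | step 15 | monoalkyl diazene from F5 | N=NCC=1CC[C@@H]2OC(C)(C)[C@H](O[Si](C)(C)C(C)(C)C)CC[C@@]2(C)C=1CC[C@]1(O[Si](CC)(CC)CC)[C@@H](C)CC[C@@H]2OC(C)(C)[C@H](O[Si](C)(C)C(C)(C)C)CC[C@]21C
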